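## Retrosynthetic overview

1. The target comes from its octa-isopropyl ether by BCl3 cleavage; the (E)-4-alkoxystyryl arm on benzo ring C comes from an iridium C–H borylation/Suzuki coupling with an (E)-β-chlorostyrene.
2. Key disconnection, used twice: each trans-2,3-diaryl-4-oxy-2,3-dihydrobenzofuran is the aromatised form of a tetrahydrobenzofuran-4-one, made by Mn(OAc)3 oxidative radical [3+2] annulation of cyclohexane-1,3-dione (a latent resorcinol) onto an (E)-stilbene. The C3–C3a bond forms by radical addition, the C2–O bond by closure onto the benzylic cation, trans.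
3. Ring order: dihydrofuran ring B on carbocycle A (the unit with the catechol), aromatise A, styryl arm on A; then dihydrofuran ring D on carbocycle C, aromatise C, styryl arm on C.
4. The stilbenes come from aryl boronates or a Grignard reagent (from catechol, resorcinol, 4-bromophenol) joined through (E)-1,2-dichloroethene as a two-carbon linchpin.
5. Absolute configuration: the first annulation gives a trans racemate that is resolved on a chiral phase; the second gives two trans diastereomers that are separated.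

Assumption: separating stereoisomers by chromatography is part of the work-up of the step that forms them and is not counted as a step.

## Route

Step 1
Reactants: 1 catechol (benzene-1,2-diol)
Product: 2 1,2-di(propan-2-yloxy)benzene
Conditions: 2-bromopropane, K2CO3, DMF, 70 °C
Reagents that add atoms: 2-bromopropane, CC(C)Br
Why: Williamson ether synthesis; isopropyl ethers survive every later step and leave at the end under BCl3.

Step 2
Reactants: 2 1,2-di(propan-2-yloxy)benzene; 3 (E)-1,2-dichloroethene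
Product: 5 4-[(E)-2-chloroethenyl]-1,2-di(propan-2-yloxy)benzene, via aryl pinacol boronate 4 (not isolated)
Conditions: [Ir(OMe)(cod)]2 (1.5 mol%), 4,4'-di-tert-butyl-2,2'-bipyridine (dtbpy), B2pin2, THF, 80 °C; then 3 (6 equiv), Pd(PPh3)4 (3 mol%), aq K3PO4, 65 °C, sealed tube
Reagents that add atoms: bis(pinacolato)diboron, CC1(C)OB(OC1(C)C)B1OC(C)(C)C(C)(C)O1 (its boron and pinacol atoms stay only in 4)
Why: Sterically controlled iridium-catalysed C–H borylation reaches only the equivalent C4/C5 positions, and the boronate then undergoes Suzuki–Miyaura mono-coupling because the doubly activated dichloride adds to zerovalent palladium faster than the product monochloride, with retention of the E geometry.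

Step 3
Reactants: 6 resorcinol (benzene-1,3-diol)
Product: 7 1,3-di(propan-2-yloxy)benzene
Conditions: 2-bromopropane, K2CO3, DMF, 70 °C
Reagents that add atoms: 2-bromopropane, CC(C)Br
Why: Williamson ether synthesis, as in step 1.

Step 4
Reactants: 7 1,3-di(propan-2-yloxy)benzene; 5 4-[(E)-2-chloroethenyl]-1,2-di(propan-2-yloxy)benzene
Product: 9 (E)-1-[3,4-di(propan-2-yloxy)phenyl]-2-[3,5-di(propan-2-yloxy)phenyl]ethene, via aryl pinacol boronate 8 (not isolated)
Conditions: [Ir(OMe)(cod)]2 (1.5 mol%), dtbpy, B2pin2, THF, 80 °C; then 5, Pd(OAc)2 (3 mol%), SPhos, aq K3PO4, 60 °C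
Reagents that add atoms: bis(pinacolato)diboron, CC1(C)OB(OC1(C)C)B1OC(C)(C)C(C)(C)O1 (its boron and pinacol atoms stay only in 8)
Why: Iridium-catalysed C–H borylation takes place at C5 of 7, the only C–H without an ortho substituent, and Suzuki–Miyaura coupling of the boronate with the alkenyl chloride proceeds with retention to give the E-stilbene.

Step 5
Reactants: 9 (E)-1-[3,4-di(propan-2-yloxy)phenyl]-2-[3,5-di(propan-2-yloxy)phenyl]ethene; 10 cyclohexane-1,3-dione
Product: 11 (2S,3S)-2-[3,4-di(propan-2-yloxy)phenyl]-3-[3,5-di(propan-2-yloxy)phenyl]-3,5,6,7-tetrahydro-1-benzofuran-4(2H)-one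
Conditions: Mn(OAc)3·2H2O (2.5 equiv), AcOH, 70 °C, N2; then preparative SFC on an amylose-based chiral stationary phase
Reagents that add atoms: none
Why: Mn(OAc)3-mediated oxidative radical [3+2] annulation, in which the trivalent-manganese enolate of 10 gives the electrophilic 2-dione radical that bonds to the alkene carbon carrying the 3,5-dialkoxyphenyl group so that the new benzylic radical lies next to the para-alkoxy donor, a second oxidation gives the benzylic cation, the enol oxygen closes on it anti to the C3 aryl group (both stereocenters set here, trans, as a racemate), and the chiral SFC delivers the (2S,3S) enantiomer.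

Step 6
Reactants: 11 (2S,3S)-2-[3,4-di(propan-2-yloxy)phenyl]-3-[3,5-di(propan-2-yloxy)phenyl]-3,5,6,7-tetrahydro-1-benzofuran-4(2H)-one
Product: 13 (2S,3S)-2-[3,4-di(propan-2-yloxy)phenyl]-3-[3,5-di(propan-2-yloxy)phenyl]-4-(propan-2-yloxy)-2,3-dihydro-1-benzofuran, via phenol 12 (not isolated)
Conditions: LiN(iPr)2, THF, −78 °C; PhS(Cl)=NtBu, −78 °C to rt; then K2CO3, 2-iodopropane, DMF, 60 °C
Reagents that add atoms: 2-iodopropane, CC(C)I
Why: Mukaiyama dehydrogenation of the kinetic C5 enolate gives the cross-conjugated dienone, which tautomerises to the phenol (aromatisation of ring A) and is O-alkylated in the same pot, while C2–H and C3–H are not acidic enough to be touched.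

Step 7
Reactants: 14 4-bromophenol
Product: 15 1-bromo-4-(propan-2-yloxy)benzene
Conditions: 2-bromopropane, K2CO3, DMF, 70 °C
Reagents that add atoms: 2-bromopropane, CC(C)Br
Why: Williamson ether synthesis.

Step 8
Reactants: 15 1-bromo-4-(propan-2-yloxy)benzene; 3 (E)-1,2-dichloroethene
Product: 17 1-[(E)-2-chloroethenyl]-4-(propan-2-yloxy)benzene, via aryl Grignard reagent 16 (not isolated)
Conditions: Mg, THF, reflux; then 3 (5 equiv), Pd(PPh3)4 (3 mol%), THF, 0 °C to rt
Reagents that add atoms: magnesium, [Mg] (stays only in 16)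
Why: Kumada–Corriu coupling in which zerovalent palladium inserts into one C–Cl bond of the activated dichloride faster than into the product monochloride, so the excess dichloride gives mono-arylation with retention of the E geometry.

Step 9
Reactants: 13 (2S,3S)-2-[3,4-di(propan-2-yloxy)phenyl]-3-[3,5-di(propan-2-yloxy)phenyl]-4-(propan-2-yloxy)-2,3-dihydro-1-benzofuran; 17 1-[(E)-2-chloroethenyl]-4-(propan-2-yloxy)benzene
Product: 19 (2S,3S)-2-[3,4-di(propan-2-yloxy)phenyl]-3-[3,5-di(propan-2-yloxy)phenyl]-4-(propan-2-yloxy)-6-[(E)-2-[4-(propan-2-yloxy)phenyl]ethenyl]-2,3-dihydro-1-benzofuran, via pinacol boronate 18 (not isolated)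
Conditions: [Ir(OMe)(cod)]2 (2.5 mol%), dtbpy, B2pin2, THF, 80 °C; then 17, Pd(OAc)2 (5 mol%), SPhos, aq K3PO4, 60 °C
Reagents that add atoms: bis(pinacolato)diboron, CC1(C)OB(OC1(C)C)B1OC(C)(C)C(C)(C)O1 (its boron and pinacol atoms stay only in 18)
Why: Iridium-catalysed C–H borylation goes to C6 of ring A, the only C–H in 13 with no ortho substituent and meta to both ring oxygens (the situation of C5 in 7), and Suzuki–Miyaura coupling with the alkenyl chloride installs the E-styryl arm without touching a stereocenter.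

Step 10
Reactants: 19 (2S,3S)-2-[3,4-di(propan-2-yloxy)phenyl]-3-[3,5-di(propan-2-yloxy)phenyl]-4-(propan-2-yloxy)-6-[(E)-2-[4-(propan-2-yloxy)phenyl]ethenyl]-2,3-dihydro-1-benzofuran; 10 cyclohexane-1,3-dione
Product: 20 (2R,3R)-3-[(2S,3S)-2-[3,4-di(propan-2-yloxy)phenyl]-3-[3,5-di(propan-2-yloxy)phenyl]-4-(propan-2-yloxy)-2,3-dihydro-1-benzofuran-6-yl]-2-[4-(propan-2-yloxy)phenyl]-3,5,6,7-tetrahydro-1-benzofuran-4(2H)-one
Conditions: Mn(OAc)3·2H2O (2.5 equiv), AcOH, 70 °C, N2; then preparative HPLC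
Reagents that add atoms: none
Why: The same Mn(OAc)3 oxidative radical [3+2] annulation, in which the dione radical adds to the alkene carbon on ring A (meta-oxygenated, no stabilisation) so that radical and cation sit next to the para-alkoxyphenyl group, closure of the enol oxygen anti to the C3 substituent sets ring D trans, and because the old stereocenters are too remote to steer the attack the (2R,3R) and (2S,3S) forms of the new ring arise in about equal amounts as separable diastereomers, of which the (2R,3R) one is carried on.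

Step 11
Reactants: 20 (2R,3R)-3-[(2S,3S)-2-[3,4-di(propan-2-yloxy)phenyl]-3-[3,5-di(propan-2-yloxy)phenyl]-4-(propan-2-yloxy)-2,3-dihydro-1-benzofuran-6-yl]-2-[4-(propan-2-yloxy)phenyl]-3,5,6,7-tetrahydro-1-benzofuran-4(2H)-one
Product: 22 (2R,3R)-3-[(2S,3S)-2-[3,4-di(propan-2-yloxy)phenyl]-3-[3,5-di(propan-2-yloxy)phenyl]-4-(propan-2-yloxy)-2,3-dihydro-1-benzofuran-6-yl]-4-(propan-2-yloxy)-2-[4-(propan-2-yloxy)phenyl]-2,3-dihydro-1-benzofuran, via phenol 21 (not isolated)
Conditions: LiN(iPr)2, THF, −78 °C; PhS(Cl)=NtBu, −78 °C to rt; then K2CO3, 2-iodopropane, DMF, 60 °C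
Reagents that add atoms: 2-iodopropane, CC(C)I
Why: Mukaiyama dehydrogenation, tautomerisation to the phenol (aromatisation of ring C) and O-alkylation as in step 6, with the ketone α-protons the only ones acidic enough for the amide base so that all four stereocenters are preserved.

Step 12
Reactants: 22 (2R,3R)-3-[(2S,3S)-2-[3,4-di(propan-2-yloxy)phenyl]-3-[3,5-di(propan-2-yloxy)phenyl]-4-(propan-2-yloxy)-2,3-dihydro-1-benzofuran-6-yl]-4-(propan-2-yloxy)-2-[4-(propan-2-yloxy)phenyl]-2,3-dihydro-1-benzofuran; 17 1-[(E)-2-chloroethenyl]-4-(propan-2-yloxy)benzene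
Product: 24 (2R,3R)-3-[(2S,3S)-2-[3,4-di(propan-2-yloxy)phenyl]-3-[3,5-di(propan-2-yloxy)phenyl]-4-(propan-2-yloxy)-2,3-dihydro-1-benzofuran-6-yl]-4-(propan-2-yloxy)-2-[4-(propan-2-yloxy)phenyl]-6-[(E)-2-[4-(propan-2-yloxy)phenyl]ethenyl]-2,3-dihydro-1-benzofuran, via pinacol boronate 23 (not isolated)
Conditions: [Ir(OMe)(cod)]2 (2.5 mol%), dtbpy, B2pin2, THF, 80 °C; then 17, Pd(OAc)2 (5 mol%), SPhos, aq K3PO4, 60 °C
Reagents that add atoms: bis(pinacolato)diboron, CC1(C)OB(OC1(C)C)B1OC(C)(C)C(C)(C)O1 (its boron and pinacol atoms stay only in 23)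
Why: C6 of ring C is now the only aromatic C–H in the molecule without an ortho substituent, so the sterically controlled iridium-catalysed C–H borylation selects it and Suzuki–Miyaura coupling then attaches the second E-styryl arm with retention.

Step 13
Reactants: 24 (2R,3R)-3-[(2S,3S)-2-[3,4-di(propan-2-yloxy)phenyl]-3-[3,5-di(propan-2-yloxy)phenyl]-4-(propan-2-yloxy)-2,3-dihydro-1-benzofuran-6-yl]-4-(propan-2-yloxy)-2-[4-(propan-2-yloxy)phenyl]-6-[(E)-2-[4-(propan-2-yloxy)phenyl]ethenyl]-2,3-dihydro-1-benzofuran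
Product: 25 (2R,3R)-3-[(2S,3S)-2-(3,4-dihydroxyphenyl)-3-(3,5-dihydroxyphenyl)-4-hydroxy-2,3-dihydro-1-benzofuran-6-yl]-2-(4-hydroxyphenyl)-6-[(E)-2-(4-hydroxyphenyl)ethenyl]-2,3-dihydro-1-benzofuran-4-ol
Conditions: BCl3 (24 equiv), CH2Cl2, −78 to 0 °C; then aq NaHCO3
Reagents that add atoms: none
Why: Lewis-acid ether cleavage in which BCl3 coordinates each aryl ether oxygen and the secondary alkyl group leaves as 2-chloropropane at low temperature, conditions under which the stilbene is inert and the stereocenters are kept (a dihydrofuran that opened at C2 would reclose trans to the fixed C3 center).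

## Compound list

1 | catechol (benzene-1,2-diol) | Oc1ccccc1O | starting material
2 | 1,2-di(propan-2-yloxy)benzene | CC(C)Oc1ccccc1OC(C)C | intermediate
3 | (E)-1,2-dichloroethene | Cl/C=C/Cl | starting material
4 | 2-[3,4-di(propan-2-yloxy)phenyl]-4,4,5,5-tetramethyl-1,3,2-dioxaborolane | CC(C)Oc1ccc(cc1OC(C)C)B1OC(C)(C)C(C)(C)O1 | intermediate
5 | 4-[(E)-2-chloroethenyl]-1,2-di(propan-2-yloxy)benzene | CC(C)Oc1ccc(/C=C/Cl)cc1OC(C)C | intermediate
6 | resorcinol (benzene-1,3-diol) | Oc1cccc(O)c1 | starting material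
7 | 1,3-di(propan-2-yloxy)benzene | CC(C)Oc1cccc(OC(C)C)c1 | intermediate
8 | 2-[3,5-di(propan-2-yloxy)phenyl]-4,4,5,5-tetramethyl-1,3,2-dioxaborolane | CC(C)Oc1cc(OC(C)C)cc(c1)B1OC(C)(C)C(C)(C)O1 | intermediate
9 | (E)-1-[3,4-di(propan-2-yloxy)phenyl]-2-[3,5-di(propan-2-yloxy)phenyl]ethene | CC(C)Oc1ccc(/C=C/c2cc(OC(C)C)cc(OC(C)C)c2)cc1OC(C)C | intermediate
10 | cyclohexane-1,3-dione | O=C1CCCC(=O)C1 | starting material
11 | (2S,3S)-2-[3,4-di(propan-2-yloxy)phenyl]-3-[3,5-di(propan-2-yloxy)phenyl]-3,5,6,7-tetrahydro-1-benzofuran-4(2H)-one | C1CC(=O)C2=C(C1)O[C@H](c1ccc(OC(C)C)c(OC(C)C)c1)[C@H]2c1cc(OC(C)C)cc(OC(C)C)c1 | intermediate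
12 | (2S,3S)-2-[3,4-di(propan-2-yloxy)phenyl]-3-[3,5-di(propan-2-yloxy)phenyl]-2,3-dihydro-1-benzofuran-4-ol | c1cc(O)c2c(c1)O[C@H](c1ccc(OC(C)C)c(OC(C)C)c1)[C@H]2c1cc(OC(C)C)cc(OC(C)C)c1 | intermediate
13 | (2S,3S)-2-[3,4-di(propan-2-yloxy)phenyl]-3-[3,5-di(propan-2-yloxy)phenyl]-4-(propan-2-yloxy)-2,3-dihydro-1-benzofuran | c1cc(OC(C)C)c2c(c1)O[C@H](c1ccc(OC(C)C)c(OC(C)C)c1)[C@H]2c1cc(OC(C)C)cc(OC(C)C)c1 | intermediate
14 | 4-bromophenol | Oc1ccc(Br)cc1 | starting material
15 | 1-bromo-4-(propan-2-yloxy)benzene | CC(C)Oc1ccc(Br)cc1 | intermediate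
16 | [4-(propan-2-yloxy)phenyl]magnesium bromide | CC(C)Oc1ccc([Mg]Br)cc1 | intermediate
17 | 1-[(E)-2-chloroethenyl]-4-(propan-2-yloxy)benzene | CC(C)Oc1ccc(/C=C/Cl)cc1 | intermediate
18 | 6-(4,4,5,5-tetramethyl-1,3,2-dioxaborolan-2-yl) derivative of 13, (2S,3S) | CC1(C)OB(OC1(C)C)c1cc(OC(C)C)c2c(c1)O[C@H](c1ccc(OC(C)C)c(OC(C)C)c1)[C@H]2c1cc(OC(C)C)cc(OC(C)C)c1 | intermediate
19 | (2S,3S)-2-[3,4-di(propan-2-yloxy)phenyl]-3-[3,5-di(propan-2-yloxy)phenyl]-4-(propan-2-yloxy)-6-[(E)-2-[4-(propan-2-yloxy)phenyl]ethenyl]-2,3-dihydro-1-benzofuran | CC(C)Oc1ccc(/C=C/c2cc(OC(C)C)c3c(c2)O[C@H](c2ccc(OC(C)C)c(OC(C)C)c2)[C@H]3c2cc(OC(C)C)cc(OC(C)C)c2)cc1 | intermediate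
20 | (2R,3R)-3-[(2S,3S)-2-[3,4-di(propan-2-yloxy)phenyl]-3-[3,5-di(propan-2-yloxy)phenyl]-4-(propan-2-yloxy)-2,3-dihydro-1-benzofuran-6-yl]-2-[4-(propan-2-yloxy)phenyl]-3,5,6,7-tetrahydro-1-benzofuran-4(2H)-one | C1CC(=O)C2=C(C1)O[C@@H](c1ccc(OC(C)C)cc1)[C@@H]2c1cc(OC(C)C)c2c(c1)O[C@H](c1ccc(OC(C)C)c(OC(C)C)c1)[C@H]2c1cc(OC(C)C)cc(OC(C)C)c1 | intermediate
21 | (2R,3R)-3-[(2S,3S)-2-[3,4-di(propan-2-yloxy)phenyl]-3-[3,5-di(propan-2-yloxy)phenyl]-4-(propan-2-yloxy)-2,3-dihydro-1-benzofuran-6-yl]-2-[4-(propan-2-yloxy)phenyl]-2,3-dihydro-1-benzofuran-4-ol | c1cc(O)c2c(c1)O[C@@H](c1ccc(OC(C)C)cc1)[C@@H]2c1cc(OC(C)C)c2c(c1)O[C@H](c1ccc(OC(C)C)c(OC(C)C)c1)[C@H]2c1cc(OC(C)C)cc(OC(C)C)c1 | intermediate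
22 | (2R,3R)-3-[(2S,3S)-2-[3,4-di(propan-2-yloxy)phenyl]-3-[3,5-di(propan-2-yloxy)phenyl]-4-(propan-2-yloxy)-2,3-dihydro-1-benzofuran-6-yl]-4-(propan-2-yloxy)-2-[4-(propan-2-yloxy)phenyl]-2,3-dihydro-1-benzofuran | c1cc(OC(C)C)c2c(c1)O[C@@H](c1ccc(OC(C)C)cc1)[C@@H]2c1cc(OC(C)C)c2c(c1)O[C@H](c1ccc(OC(C)C)c(OC(C)C)c1)[C@H]2c1cc(OC(C)C)cc(OC(C)C)c1 | intermediate
23 | 6-(4,4,5,5-tetramethyl-1,3,2-dioxaborolan-2-yl) derivative of 22 (boron on ring C), (2R,3R) and (2S,3S) as in 22 | CC1(C)OB(OC1(C)C)c1cc(OC(C)C)c2c(c1)O[C@@H](c1ccc(OC(C)C)cc1)[C@@H]2c1cc(OC(C)C)c2c(c1)O[C@H](c1ccc(OC(C)C)c(OC(C)C)c1)[C@H]2c1cc(OC(C)C)cc(OC(C)C)c1 | intermediate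
24 | octa-isopropyl ether of 25: (2R,3R)-3-[(2S,3S)-2-[3,4-di(propan-2-yloxy)phenyl]-3-[3,5-di(propan-2-yloxy)phenyl]-4-(propan-2-yloxy)-2,3-dihydro-1-benzofuran-6-yl]-4-(propan-2-yloxy)-2-[4-(propan-2-yloxy)phenyl]-6-[(E)-2-[4-(propan-2-yloxy)phenyl]ethenyl]-2,3-dihydro-1-benzofuran | CC(C)Oc1ccc(/C=C/c2cc(OC(C)C)c3c(c2)O[C@@H](c2ccc(OC(C)C)cc2)[C@@H]3c2cc(OC(C)C)c3c(c2)O[C@H](c2ccc(OC(C)C)c(OC(C)C)c2)[C@H]3c2cc(OC(C)C)cc(OC(C)C)c2)cc1 | intermediate
25 | CNP0107857.3: (2R,3R)-3-[(2S,3S)-2-(3,4-dihydroxyphenyl)-3-(3,5-dihydroxyphenyl)-4-hydroxy-2,3-dihydro-1-benzofuran-6-yl]-2-(4-hydroxyphenyl)-6-[(E)-2-(4-hydroxyphenyl)ethenyl]-2,3-dihydro-1-benzofuran-4-ol | Oc1ccc(/C=C/c2cc(O)c3c(c2)O[C@@H](c2ccc(O)cc2)[C@@H]3c2cc(O)c3c(c2)O[C@H](c2ccc(O)c(O)c2)[C@H]3c2cc(O)cc(O)c2)cc1 | target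

## Step count and weak points

Total: 13 steps. Longest linear sequence: 10 steps (steps 1, 2, 4, 5, 6, 9, 10, 11, 12, 13).

The three steps most likely to fail:

**Step 10 (second radical annulation).** It is run on the most valuable electron-rich substrate under a stoichiometric oxidant and has no control over which face of the alkene is attacked, so half the material is the wrong diastereomer at best. The fallback sets out from 10 and 19 and comes back at 20. Diazo transfer to 10 (4-acetamidobenzenesulfonyl azide, Et3N, MeCN) gives 2-diazocyclohexane-1,3-dione F1. Decomposition of F1 by a chiral dirhodium carboxylate, Rh2(S-PTTL)4 (dirhodium tetrakis[N-phthaloyl-(S)-tert-leucinate]) or its enantiomer, in CH2Cl2 in the presence of 19 gives 20 by a carbenoid formal [3+2] cycloaddition. The electrophilic carbenoid carbon bonds to the same alkene carbon as the radical did and the carbonyl oxygen closes the ring trans. This is a two-electron, catalyst-bound process without a stoichiometric oxidant, so the chiral ligand sphere rather than the remote stereocenters can choose the alkene face.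

**Step 12 (C–H borylation at C6 of ring C).** The position ortho to the ring oxygen (C7) is only lightly shielded and is known to be activated in fused aryl ethers, so a C7 boronate may compete. The fallback sets out from 22 and comes back at 24. Iridium-catalysed C–H silylation of 22 with HSiMe(OSiMe3)2 ([Ir(OMe)(cod)]2, 2,4,7-trimethyl-1,10-phenanthroline, cyclohexene as hydrogen acceptor, THF, 80 °C) responds more strictly to sterics than borylation. It gives the aryl silane 3-[ring C C6-yl]-1,1,1,3,5,5,5-heptamethyltrisiloxane F2. Hiyama–Denmark coupling of F2 with 17 (Pd(OAc)2, 1,2-bis(dicyclohexylphosphino)ethane, KOSiMe3, toluene, 100 °C) gives 24.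

**Step 13 (eightfold ether cleavage).** It must go to completion on a molecule that carries an acid-sensitive stilbene, and isopropyl cations may alkylate the freed resorcinol rings. The fallback sets out from 22 (with 3 and 14) and comes back at 25; it removes the ethers before the stilbene exists and ends with a coupling that needs no protecting groups. Compound 22 is borylated as in step 12 (through 23) and coupled in the same pot with excess 3 (Pd(PPh3)4, aq K3PO4, as in step 2) to give the 6-[(E)-2-chloroethenyl] derivative of 22 F3. BCl3 in CH2Cl2 then cleaves the seven ethers of this alkenyl chloride, which is inert to the Lewis acid, and gives the heptaphenol F4. Separately 14 is borylated (Pd(dppf)Cl2, B2pin2, KOAc, dioxane, 80 °C) to 4-(4,4,5,5-tetramethyl-1,3,2-dioxaborolan-2-yl)phenol F5. Suzuki–Miyaura coupling of F4 with F5 (Pd(OAc)2, SPhos, K3PO4, degassed dioxane/water, 60 °C) gives 25 directly.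

Further compounds

F1 | step 10 | 2-diazocyclohexane-1,3-dione | O=C1CCCC(=O)C1=[N+]=[N-]
F2 | step 12 | 3-[(2R,3R)-3-[(2S,3S)-2-[3,4-di(propan-2-yloxy)phenyl]-3-[3,5-di(propan-2-yloxy)phenyl]-4-(propan-2-yloxy)-2,3-dihydro-1-benzofuran-6-yl]-4-(propan-2-yloxy)-2-[4-(propan-2-yloxy)phenyl]-2,3-dihydro-1-benzofuran-6-yl]-1,1,1,3,5,5,5-heptamethyltrisiloxane | C[Si](O[Si](C)(C)C)(O[Si](C)(C)C)c1cc(OC(C)C)c2c(c1)O[C@@H](c1ccc(OC(C)C)cc1)[C@@H]2c1cc(OC(C)C)c2c(c1)O[C@H](c1ccc(OC(C)C)c(OC(C)C)c1)[C@H]2c1cc(OC(C)C)cc(OC(C)C)c1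
F3 | step 13 | (2R,3R)-6-[(E)-2-chloroethenyl]-3-[(2S,3S)-2-[3,4-di(propan-2-yloxy)phenyl]-3-[3,5-di(propan-2-yloxy)phenyl]-4-(propan-2-yloxy)-2,3-dihydro-1-benzofuran-6-yl]-4-(propan-2-yloxy)-2-[4-(propan-2-yloxy)phenyl]-2,3-dihydro-1-benzofuran | Cl/C=C/c1cc(OC(C)C)c2c(c1)O[C@@H](c1ccc(OC(C)C)cc1)[C@@H]2c1cc(OC(C)C)c2c(c1)O[C@H](c1ccc(OC(C)C)c(OC(C)C)c1)[C@H]2c1cc(OC(C)C)cc(OC(C)C)c1
F4 | step 13 | (2R,3R)-6-[(E)-2-chloroethenyl]-3-[(2S,3S)-2-(3,4-dihydroxyphenyl)-3-(3,5-dihydroxyphenyl)-4-hydroxy-2,3-dihydro-1-benzofuran-6-yl]-2-(4-hydroxyphenyl)-2,3-dihydro-1-benzofuran-4-ol | Cl/C=C/c1cc(O)c2c(c1)O[C@@H](c1ccc(O)cc1)[C@@H]2c1cc(O)c2c(c1)O[C@H](c1ccc(O)c(O)c1)[C@H]2c1cc(O)cc(O)c1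
F5 | step 13 | 4-(4,4,5,5-tetramethyl-1,3,2-dioxaborolan-2-yl)phenol | CC1(C)OB(OC1(C)C)c1ccc(O)cc1
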